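**Retrosynthetic overview**
1. Target 15 ⇐ aryl silyl ether 12: the phenolic TIPS group is exchanged for the angelate in the last step (fluoride, angelic anhydride).
2. 12 ⇐ (R)-aryl oxirane 7 + formaldehyde 8 + tigloyl chloride 9: the quaternary C–CH2O bond is cut to a configurationally stable oxiranyllithium (the epoxide carbon as nucleophile) and CH2O. Trapping with retention turns the tertiary stereocentre into the quaternary one.
3. 7 ⇐ α-chloroketone 5: asymmetric transfer hydrogenation, then chlorohydrin closure. The oxirane is the only ring made in the route and is formed before the quaternary centre is built on it; the benzene ring is bought.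
4. 5 ⇐ 2,5-dimethoxytoluene 1 + chloroacetyl chloride 2: Friedel–Crafts acylation with ortho-demethylation, then O-silylation.

Assumption: as the SMILES reads, the oxirane carbon is (R) (aryl is its lowest-priority substituent), the aryl ester is the angelate (Z) and the alkyl ester the tiglate (E); angelic anhydride, tigloyl chloride and paraformaldehyde are bought.

**Step 1**
Reactants: 1 2,5-dimethoxytoluene; 2 chloroacetyl chloride
Product: 4 2-chloro-1-(2-hydroxy-5-methoxy-4-methylphenyl)ethan-1-one, via dimethoxy chloroketone 3 (not isolated)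
Conditions: AlCl3 (2.5 equiv), CH2Cl2, 0 °C then reflux; ice/2 M HCl work-up
Reagents that add atoms: none
Why: Friedel–Crafts acylation occurs para to the methyl group and ortho to a methoxy group (the most activated and least hindered position of 1), and the excess AlCl3 then cleaves only the methyl ether chelated to the new ketone (ortho-selective Lewis-acid demethylation), so the two hydroquinone oxygens are differentiated in one operation.

**Step 2**
Reactants: 4 2-chloro-1-(2-hydroxy-5-methoxy-4-methylphenyl)ethan-1-one
Product: 5 2-chloro-1-[5-methoxy-4-methyl-2-(triisopropylsilyloxy)phenyl]ethan-1-one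
Conditions: TIPSOTf (1.2 equiv), 2,6-lutidine (1.5 equiv), CH2Cl2, –78 to 0 °C
Reagents that add atoms: triisopropylsilyl trifluoromethanesulfonate, CC(C)[Si](OS(=O)(=O)C(F)(F)F)(C(C)C)C(C)C
Why: Phenol O-silylation with a silyl triflate and the hindered base 2,6-lutidine (which does not alkylate at the phenacyl chloride) installs a bulky TIPS ether that withstands s-BuLi, is slow to undergo anionic silyl shifts and is later removed by fluoride.

**Step 3**
Reactants: 5 2-chloro-1-[5-methoxy-4-methyl-2-(triisopropylsilyloxy)phenyl]ethan-1-one
Product: 7 (2R)-2-[5-methoxy-4-methyl-2-(triisopropylsilyloxy)phenyl]oxirane, via (R)-chlorohydrin 6 (not isolated)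
Conditions: Cp*RhCl[(S,S)-TsDPEN] (0.5 mol%), HCO2H/Et3N (5:2), EtOAc, 25 °C; extractive work-up, crude 6 then KOtBu (1.1 equiv), THF, –20 to 0 °C
Reagents that add atoms: none
Why: Noyori–Ikariya asymmetric transfer hydrogenation with the (S,S)-TsDPEN catalyst delivers hydride to the ketone face that turns acetophenone into (S)-1-phenylethanol, which here is the (R)-chlorohydrin because CH2Cl outranks the aryl group, and the potassium alkoxide then closes the oxirane by intramolecular Williamson (3-exo-tet) displacement at CH2Cl without touching the stereocentre.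

**Step 4**
Reactants: 7 (2R)-2-[5-methoxy-4-methyl-2-(triisopropylsilyloxy)phenyl]oxirane; 8 formaldehyde; 9 tigloyl chloride
Product: 12 [(2R)-2-[5-methoxy-4-methyl-2-(triisopropylsilyloxy)phenyl]oxiran-2-yl]methyl (2E)-2-methylbut-2-enoate, via oxiranyllithium 10 (not isolated), via lithium alkoxide 11 (not isolated)
Conditions: s-BuLi (1.3 equiv), TMEDA (3 equiv), THF, –98 °C, 20 min; monomeric CH2O (ca. 2 equiv, cold THF solution from cracked paraformaldehyde, added until the anion colour fades), –98 to –78 °C; tigloyl chloride (3 equiv), –78 to –20 °C; NaHCO3 work-up; Et3N-deactivated silica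
Reagents that add atoms: none
Why: Benzylic α-deprotonation of the aryl oxirane by s-BuLi/TMEDA gives an oxiranyllithium that is configurationally stable at –98 °C and adds to formaldehyde with retention (stereoretentive electrophilic trapping of a lithiated styrene oxide), so the epoxide carbon acts as the nucleophile toward a carbonyl carbon, the tertiary stereocentre becomes the quaternary (R) centre of the target in one step, and the lithium alkoxide is esterified in the same flask by the acid chloride (its Payne rearrangement is degenerate and returns the same enantiomer).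

**Step 5**
Reactants: 12 [(2R)-2-[5-methoxy-4-methyl-2-(triisopropylsilyloxy)phenyl]oxiran-2-yl]methyl (2E)-2-methylbut-2-enoate; 13 angelic anhydride
Product: 15 [(2R)-2-(5-methoxy-4-methyl-2-{[(2Z)-2-methylbut-2-enoyl]oxy}phenyl)oxiran-2-yl]methyl (2E)-2-methylbut-2-enoate (target), via tetrabutylammonium phenoxide 14 (not isolated)
Conditions: angelic anhydride (2 equiv), THF, –40 °C; TBAF (1.1 equiv, 1 M in THF) added over 30 min; –40 to 0 °C; pH 7 buffer work-up
Reagents that add atoms: none
Why: Fluoride cleaves the aryl O–Si bond and the phenoxide is acylated as it forms by the anhydride already in solution (one-pot desilylation–acylation), a low-temperature, non-acidic exchange that leaves the acid-labile aryl oxirane, the tiglate and the Z geometry of the angelate intact.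

**Compound list**
1 | 2,5-dimethoxytoluene (1,4-dimethoxy-2-methylbenzene) | Cc1cc(OC)ccc1OC | starting material
2 | chloroacetyl chloride | ClCC(Cl)=O | starting material
3 | 2-chloro-1-(2,5-dimethoxy-4-methylphenyl)ethan-1-one | Cc1cc(OC)c(C(=O)CCl)cc1OC | intermediate (not isolated)
4 | 2-chloro-1-(2-hydroxy-5-methoxy-4-methylphenyl)ethan-1-one | Cc1cc(O)c(C(=O)CCl)cc1OC | intermediate
5 | 2-chloro-1-[5-methoxy-4-methyl-2-(triisopropylsilyloxy)phenyl]ethan-1-one | Cc1cc(O[Si](C(C)C)(C(C)C)C(C)C)c(C(=O)CCl)cc1OC | intermediate
6 | (1R)-2-chloro-1-[5-methoxy-4-methyl-2-(triisopropylsilyloxy)phenyl]ethan-1-ol | Cc1cc(O[Si](C(C)C)(C(C)C)C(C)C)c([C@@H](O)CCl)cc1OC | intermediate (not isolated)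
7 | (2R)-2-[5-methoxy-4-methyl-2-(triisopropylsilyloxy)phenyl]oxirane | Cc1cc(O[Si](C(C)C)(C(C)C)C(C)C)c([C@@H]2CO2)cc1OC | intermediate
8 | formaldehyde (monomer, from paraformaldehyde) | C=O | starting material
9 | tigloyl chloride, (2E)-2-methylbut-2-enoyl chloride | ClC(=O)/C(C)=C/C | starting material
10 | [(2R)-2-[5-methoxy-4-methyl-2-(triisopropylsilyloxy)phenyl]oxiran-2-yl]lithium (Li in place of the oxirane H of 7, same spatial arrangement) | Cc1cc(O[Si](C(C)C)(C(C)C)C(C)C)c([C@]2([Li])CO2)cc1OC | intermediate (not isolated)
11 | lithium {2-[5-methoxy-4-methyl-2-(triisopropylsilyloxy)phenyl]oxiran-2-yl}methoxide (CH2OLi where 10 carries Li, spatial arrangement as in 12) | Cc1cc(O[Si](C(C)C)(C(C)C)C(C)C)c([C@]2(CO[Li])CO2)cc1OC | intermediate (not isolated)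
12 | [(2R)-2-[5-methoxy-4-methyl-2-(triisopropylsilyloxy)phenyl]oxiran-2-yl]methyl (2E)-2-methylbut-2-enoate | Cc1cc(O[Si](C(C)C)(C(C)C)C(C)C)c([C@]2(COC(=O)/C(C)=C/C)CO2)cc1OC | intermediate
13 | angelic anhydride, (2Z)-2-methylbut-2-enoic anhydride | C/C=C(/C)C(=O)OC(=O)/C(C)=C\C | starting material
14 | tetrabutylammonium 4-methoxy-5-methyl-2-[(2R)-2-{[(2E)-2-methylbut-2-enoyl]oxymethyl}oxiran-2-yl]phenolate | Cc1cc([O-])c([C@]2(COC(=O)/C(C)=C/C)CO2)cc1OC.CCCC[N+](CCCC)(CCCC)CCCC | intermediate (not isolated)
15 | [(2R)-2-(5-methoxy-4-methyl-2-{[(2Z)-2-methylbut-2-enoyl]oxy}phenyl)oxiran-2-yl]methyl (2E)-2-methylbut-2-enoate | C/C=C(/C)C(=O)Oc1cc(C)c(OC)cc1[C@]1(COC(=O)/C(C)=C/C)CO1 | target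

**Step count and risks**
Total steps: 5. Longest linear sequence: 5 (1 → 4 → 5 → 7 → 12 → 15). Cracking paraformaldehyde to monomeric CH2O is a reagent preparation and is not counted.

Most at risk is step 4. The electron-rich ring slows the α-deprotonation of 7, and ring lithiation next to the OMe group or an oxygen-to-carbon silyl shift could compete. The oxiranyllithium 10 decomposes or racemises if it warms. Excess CH2O can give hemiformal esters, and TMEDA with the acid chloride can give some deconjugated ester through a vinylketene. The fallback sets out from 5. Displacement of chloride with potassium tiglate (cat. Bu4NI, acetone, 40 °C) gives 2-[5-methoxy-4-methyl-2-(triisopropylsilyloxy)phenyl]-2-oxoethyl (2E)-2-methylbut-2-enoate F1. F1 is then epoxidised by catalytic asymmetric Corey–Chaykovsky methylene transfer: dimethylsulfoxonium methylide (from Me3S(O)I and NaH), LaLi3(binaphthoxide)3 (5 mol%), (2,4,6-trimethoxyphenyl)3P=O (5 mol%), THF, room temperature. Here the ylide carbon is the nucleophilic partner of the ketone carbon, and the oxirane and the quaternary stereocentre are made together by facial selection at the ketone. This comes back to the route at 12. The binaphthol antipode giving the (R)-epoxide is fixed by a pilot run. The extension from methyl ketones to an acyloxymethyl ketone is unproven and the ee is uncertain.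

Second is step 5. The naked phenoxide 14 sits ortho to a benzylic oxirane and could open it (ortho-quinone methide, loss of ee) or take over the tiglate by acyl shift. Fluoride can also be consumed by the anhydride so that the desilylation stalls. The fallback sets out from 12 and uses a fluoride-catalysed silyl-to-acyl exchange. (2Z)-2-Methylbut-2-enoyl fluoride F2 is made from bought angelic acid with cyanuric fluoride and pyridine (CH2Cl2, –10 °C). F2 (1.5 equiv) and Bu4N[Ph3SiF2] (5 mol%) in THF at –20 °C then convert 12 directly. Each phenoxide is formed only when an acylation releases fluoride and is surrounded by excess acyl fluoride, so it never accumulates. This comes back to the route at 15.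

Third is step 3. The ortho-OTIPS group twists the aryl ketone and may lower the rate or the ee of the transfer hydrogenation. The fallback sets out from 5. NaBH4 (MeOH/THF, 0 °C) gives racemic 2-chloro-1-[5-methoxy-4-methyl-2-(triisopropylsilyloxy)phenyl]ethan-1-ol F3, and KOtBu (THF, –20 °C) closes it to racemic 2-[5-methoxy-4-methyl-2-(triisopropylsilyloxy)phenyl]oxirane F4. Hydrolytic kinetic resolution with (R,R)-(salen)Co(OAc) (1 mol%) and H2O (0.55 equiv) in THF (0 °C to room temperature) hydrolyses the (S)-epoxide to (1S)-1-[5-methoxy-4-methyl-2-(triisopropylsilyloxy)phenyl]ethane-1,2-diol F5. The (R,R) antipode is chosen by analogy with styrene oxide and should be confirmed on a small scale. The unreacted (R)-epoxide (at most 50%) is isolated, which comes back to the route at 7.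

**Further compounds**
F1 | step 4 | 2-[5-methoxy-4-methyl-2-(triisopropylsilyloxy)phenyl]-2-oxoethyl (2E)-2-methylbut-2-enoate | Cc1cc(O[Si](C(C)C)(C(C)C)C(C)C)c(C(=O)COC(=O)/C(C)=C/C)cc1OC
F2 | step 5 | (2Z)-2-methylbut-2-enoyl fluoride (angeloyl fluoride) | C/C=C(/C)C(F)=O
F3 | step 3 | rac-2-chloro-1-[5-methoxy-4-methyl-2-(triisopropylsilyloxy)phenyl]ethan-1-ol | Cc1cc(O[Si](C(C)C)(C(C)C)C(C)C)c(C(O)CCl)cc1OC
F4 | step 3 | rac-2-[5-methoxy-4-methyl-2-(triisopropylsilyloxy)phenyl]oxirane | Cc1cc(O[Si](C(C)C)(C(C)C)C(C)C)c(C2CO2)cc1OC
F5 | step 3 | (1S)-1-[5-methoxy-4-methyl-2-(triisopropylsilyloxy)phenyl]ethane-1,2-diol | Cc1cc(O[Si](C(C)C)(C(C)C)C(C)C)c([C@H](O)CO)cc1OC
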